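The rate constants are those of an exercise; what happens was integrated by code.

In a one-step world, starting material and partner would relax to the equilibrium of step 1 and a single ratio would tell the end, but this flask has side steps.

    starting material + partner + free catalyst ⇌ product + free catalyst, rate k1*[starting material]*[partner]*[free catalyst] forward; the back reaction follows from the equilibrium constant (K1 = 7.1 M⁻¹, k1 = 5000 M⁻² h⁻¹)
    starting material + free catalyst → spent catalyst (k2 = 1.9 M⁻¹ h⁻¹)
    partner + precatalyst → free catalyst + spent reagent (k3 = 1.1 M⁻¹ h⁻¹)
    starting material + protic impurity → quenched substrate (k4 = 710 M⁻¹ h⁻¹)

the same everywhere: starting material 0.019 M; partner 0.0285 M; precatalyst 1.5 mM; time 5.0 d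
- Saturday's: protic impurity 7.60 mM
- Monday's: protic impurity 15.0 mM
- Sunday's: protic impurity 3.80 mM

* which of these there is most of at the end, counted by the starting material in it, Saturday's (starting material / product)
* which of these there is most of at the end, counted by the starting material in it, Monday's (starting material / product)
* which of these there is most of at the end, counted by the starting material in it, Sunday's (starting material / product)
* amount of the one of these that there is most of at the end, in percent of the starting material charged, Saturday's
* amount of the one of these that there is most of at the end, in percent of the starting material charged, Monday's
* amount of the one of these that there is most of at the end, in percent of the starting material charged, Sunday's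

*Who gets the starting material first?* The protic impurity. On Sunday's, the half-life of starting material by step 4 is 0.26 h, reckoned with the impurity held at its charge; the charge is 3.80 mM, so step 4 takes a part of the starting material and then stops for want of impurity. Precatalyst frees its catalyst on a clock τ, the reciprocal of k3 times the partner charged, 31.9 h, so the quench comes first. Each impurity takes one starting material. Sunday's therefore has 15.2 mM in the pool Q, the starting material charged minus the protic impurity charged. Saturday's has 11.4 mM and Monday's 4.00 mM.

*And then?* Step 1 splits Q, with product over starting material equal to K1 times partner, 0.20 at Sunday's start. Precatalyst claims some partner, so I divide Q by D, which is one plus K1 times partner charged less precatalyst charged: 1.19.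

*Does that equilibrium arrive?* With the whole catalyst charge free, the clock of step 1 is 4.68 h, shorter than τ, so the split follows the catalyst as it appears. This is thermodynamic control.

*You treated Q as intact. What eats it?* Step 2: each spent catalyst costs one starting material, at most 1.5 mM, small against Sunday's Q. So I compute only that correction. Catalyst appears after about τ and then dies at k2 times Q/D, which gives the spent amount Z as the charge times one minus exp(−k2(Q/D)(t−τ)). That is 1.20 mM on Saturday's, 0.645 mM on Monday's and 1.32 mM on Sunday's.

*Commit.* Starting material is (Q−Z)/D, and product is the rest of Q−Z. The leader is starting material on Saturday's, starting material on Monday's and starting material on Sunday's. The amounts are 45.1%, 14.8% and 61.3%.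

The forecast names starting material for each flask, with 46% (44.5% to 47.5%) on Saturday's, 15.1% (14.3% to 16%) on Monday's and 62.5% (60.5% to 64.5%) on Sunday's. It starts from the same ground, “the usable pool is 19 minus impurity”, but it divides by 1.18 where I divide by D, and it takes off 1.1, 0.6 and 1.2 mM of spent catalyst on Saturday's, Monday's and Sunday's where I take off Z; both differences put my figures a little lower.

The simulation has starting material leading on Saturday's at 45.9%, starting material on Monday's at 15.1% and starting material on Sunday's at 62.5%. On Sunday's, step 4 had half its turnover behind it at 0.0546 h, while step 3 had 31% of its turnover behind it at 0.500 d. Saturday's moves 6 points, past the forecast's range, with protic impurity at 6.22 mM or 9.00 mM. With spent catalyst and partner as they stood at the end, Q gives 62.5% on Sunday's. The neighbour, Sunday's with 0.0060 M of precatalyst, has the same Q, which gives 48.9%, and it holds 48.9%.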